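Z takes one Q.D and one L.Q, and Q.D can form only from D, which enters from J at a bounded pace, so I reckoned Z from that supply.

    L + Q → L.Q (k1 = 14 /M/h)
    Q + D → Q.D (k2 = 16 /M/h)
    L.Q + Q.D → Z (k3 = 18 /M/h)
    L + Q.D → L.Q.D (k4 = 89 /M/h)
    J ⇌ D, rate k5*(csat - [D]) (k5 = 1.1 /h, csat = 1.5 mM)

| setting | west | east |
|---|---|---|
| L | 19 mM | 19 mM |
| Q | 38.0 mM | 76.0 mM |
| J | 1.5 mM (held) | 1.5 mM (held) |
| time | 20 h | 20 h |

- at the start none of D is dissolved
- run time (west): 20 h

1. which of these there is most of at the end, counted by the L in it, west (L.Q / L.Q.D / Z / L)
2. which of these there is most of at the end, counted by the L in it, east (L.Q / L.Q.D / Z / L)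
3. the largest of these amounts at the end, in percent of the L charged, west
4. the largest of these amounts at the end, in percent of the L charged, east

I turned the question round and asked what must hold for Z to lead L.Q at the end: the Q.D made must exceed half of the L charged, 9.50 mM. In west L has a half-life of 1.3 h, shorter than the run, so I let each L take one Q at once, which left c(Q) at 19.0 mM in west and 57.0 mM in east. D then holds steady, since in west it relaxes within 0.712 h, less than the run. Q consumes D in a pseudo-first-order way, so Q.D forms at the ceiling of 1.65 mM/h times the share of that consumption in consumption plus transfer: 0.357 mM/h in west, 0.748 mM/h in east. With c(Q) held constant, the integral is rate times time, and I called this the dose of Q.D, the total formed over the run: 7.15 mM in west, less than needed, and 15.0 mM in east, more than needed. Part of the dose stands unreacted, as the rate divided by 18 /M/h and c(L.Q). Subtracting that stock, and neglecting L and L.Q.D, I reckoned L.Q at 70.2 % in west and Z at 53.8 % in east.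

The forecast gave L.Q at 68 % in west and Z at 55 % in east, holding that “the doubled Q in the east drives enough Q.D formation to make Z the largest amount”. The simulation gave L.Q at 70.7 % in west and Z at 51.1 % in east.

In the neighbour of east charged with 32 mM of L, the dose came to 12.9 mM, below half of that charge, and the flask ended with L.Q at 67.5 % and Z at 29.5 %. West had not come to rest at 20.0 h: by 200 h Z had risen there from 21.8 % to 91.5 % and L.Q had fallen from 70.7 % to 1.04 %, and east, left as long, had Z at 96.6 %.

The rate constants come from no measurement; the result is computed.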